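Count the reagent before you read the curve: that is how I began on the amber run, which is the very flask asked about, followed up to 50.0 min.

| flask | substrate | reagent in the second phase | protic impurity | remark | time | volume of the second phase over the first |
|---|---|---|---|---|---|---|
| amber | 0.29 M | 0.348 M | 0.087 M | the very flask that is asked about, followed so far |  |  |
| flask | 0.29 M | 0.348 M | 0.0870 M |  | 2.5 h | 0.25 |

- amber (time / min: product / %, substrate / %): 4.00: 36, 64; 6.00: 51, 50; 10.0: 67, 29; 15.0: 78, 20; 25.0: 85, 10; 50.0: 96, 3

(standard deviation of a reading: 2 percentage points)

* the product standing at 2.5 h, as a percentage of the substrate charged
* the change that raises the amount of product at 2.5 h, in percent of the substrate charged most ("none" if none brings more than 2 percentage points) (gamma / beta / none)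
* amount of product at 2.5 h, in percent of the substrate charged, after gamma

- gamma: doubling the amount of reagent in the second phase, all else as stated
- beta: doubling the transfer coefficient of the reagent in the second phase, all else as stated

- in the second phase: reagent in the second phase; everything else is in the first
- charges count per volume of the first phase; a concentration in a rate is the amount of a species over the volume of its own phase; every rate counts per litre of the first phase
- the earlier runs were read with a standard deviation of 2 percentage points
- the earlier runs hold the two phases in the same ratio of volumes as the flask asked about

The reagent budget, c(reagent in the second phase) less c(protic impurity), over c(substrate), came to 90.0 %. It is the share of the substrate that can become product if the protic impurity takes its whole charge one for one, and on that count the reagent is the limiting reagent.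

I then watched the amber run in slow motion. Over the first 4.00 min product appeared at a mean of 0.0261 M min⁻¹, reckoned from that one scattered reading, which stood for 0.104 M of the 0.348 M of reagent charged. At 15.0 min the reagent not yet in product was 0.122 M, less than the 0.145 M claimed by the substrate read then plus the charged impurity, so the shortfall was about to matter. Over the last stretch product gained a mean of 0.00128 M min⁻¹, slower than over the first stretch, and the last reading stood 6 percentage points above the budget, against a scatter of 2 points.

I took the budget as a floor and committed to 93.0 % at 2.5 h, midway between it and that reading. Gamma lifts the budget to 210 %, so I chose gamma, expecting about 7 points from it; beta leaves the budget unchanged.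

The forecast differed from me, with 98 %, best change none and 99.7 % after gamma, on the ground that “So the impurity consumes little reagent, at least on this timescale.”

The flask gave 92.3 %, best change gamma, worth 7.3 points against −0.052 points for beta, and 99.7 % after gamma.

    2 reagent in the reaction phase → homo dimer (k = 0.00130 M⁻¹ s⁻¹)
    reagent in the reaction phase + protic impurity → quenched reagent (k = 0.0540 M⁻¹ s⁻¹)
    reagent in the reaction phase ⇌ reagent in the second phase, rate k3*([reagent in the reaction phase] - [reagent in the second phase]/K3) per volume of the first phase (partition coefficient = 0.540, kL = 3.50 × 10⁻⁴ s⁻¹)
    substrate + reagent in the reaction phase → product (k = 0.0690 M⁻¹ s⁻¹)
    substrate ⇌ dormant form (K = 0.370, k = 5.80 × 10⁻⁵ s⁻¹)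

The flask's product stood 2.3 points above the budget of 90.0 %, with 10 % of the protic impurity left and 0 % of the reagent in the second phase. The neighbour charged with 1.2 M of substrate has a budget of 21.8 %, and even the whole reagent charge covers 29.0 % of its substrate. That neighbour gave 27.4 %, between the two, with 77 % of its protic impurity left and 56 % of its substrate still standing.

Readings and results were generated by integration from invented constants; noise was put on by code.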